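## Retrosynthetic overview

- **Numbering** (ring atoms in target-SMILES order): C1 (bears =CH2), C2, C3 (quaternary bridgehead), C4, C5 (carbinol), C6 (CH bridgehead), C7 (C–Me bridge), C8–C10, C11 (CMe2). Ring A = C3, C7–C11; ring B = C3–C7; ring C = C1, C2, C3, C7, C6.
- **Feature used:** the run of three contiguous quaternary carbons C11–C3–C7. The C3–C11 bond ties a CMe2 carbon to a bridgehead lying β to C1, so with C1 as a ketone this bond is the union of a tertiary radical with an enone β-carbon.
- **Disconnections, backwards:**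
  - caffeate C5–O (acylation)
  - exo C5–OH (endo-face hydride on the C5 ketone)
  - C1=CH2 (from the C1 ketone via enol triflate and allylsilane)
  - C5–C6 (aldol, ring B)
  - C3–C11 (hydrogen-atom-transfer radical conjugate addition, ring A)
  - C3–C4 (Mukaiyama–Michael)
  - C7–CH3 (copper-catalysed asymmetric conjugate addition)
- **Ring order:** ring C is bought as a cyclopentenone, ring A closes in step 6, ring B closes in step 9.

Key step: step 6

Assumption: the phosphoramidite enantiomer that delivers (R)-7 is used; its sense of induction is to be confirmed on a first batch, both ligand enantiomers being equally accessible.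

## Route

Step 1
Reactants: 1 5-bromo-2-methylpent-1-ene; 2 3-ethoxycyclopent-2-en-1-one
Product: 5 3-(4-methylpent-4-en-1-yl)cyclopent-2-en-1-one, via Grignard reagent 3 (not isolated), via tertiary carbinol adduct 4 (not isolated)
Conditions: Mg, THF, 40 °C; add 2, THF, 0 °C; then 1 M HCl, rt
Reagents that add atoms: none
Why: Stork–Danheiser-type sequence in which the Grignard reagent adds 1,2 to the vinylogous ester and acid hydrolysis of the 3-ethoxy allylic alcohol transposes the carbonyl to give the β-alkyl enone, with no stereocentre formed.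

Step 2
Reactants: 5 3-(4-methylpent-4-en-1-yl)cyclopent-2-en-1-one
Product: 7 (3R)-3-methyl-3-(4-methylpent-4-en-1-yl)cyclopentan-1-one, via dimethylaluminium enolate 6 (not isolated)
Conditions: Me3Al (2 equiv), Cu(OTf)2 (5 mol %), chiral phosphoramidite from 2,2′-biphenol and bis[1-(2-naphthyl)ethyl]amine (10 mol %), Et2O, −30 °C; then 1 M HCl
Reagents that add atoms: trimethylaluminium, C[Al](C)C
Why: Copper-catalysed asymmetric conjugate addition of a trialkylaluminium to a β-substituted cyclopentenone, a known way to all-carbon quaternary centres, in which the chiral phosphoramidite–copper complex selects the enone face and so sets C7 as R.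

Step 3
Reactants: 7 (3R)-3-methyl-3-(4-methylpent-4-en-1-yl)cyclopentan-1-one
Product: 8 (4S)-4-methyl-4-(4-methylpent-4-en-1-yl)cyclopent-2-en-1-one
Conditions: IBX (2.5 equiv), DMSO, 70 °C
Reagents that add atoms: none
Why: IBX-mediated α,β-dehydrogenation of a ketone, which can only give the C2=C3 enone because quaternary C7 offers no hydrogen next to C6, and which leaves the isolated alkene and C7 (now S by a priority change only) untouched.

Step 4
Reactants: 8 (4S)-4-methyl-4-(4-methylpent-4-en-1-yl)cyclopent-2-en-1-one; 9 tert-butyl[(1-methoxyethenyl)oxy]dimethylsilane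
Product: 10 methyl 2-[(5S)-3-(tert-butyldimethylsilyloxy)-5-methyl-5-(4-methylpent-4-en-1-yl)cyclopent-2-en-1-yl]acetate (both C3 epimers)
Conditions: t-BuMe2SiOTf (10 mol %), CH2Cl2, −78 °C; Et3N quench
Reagents that add atoms: none
Why: Mukaiyama–Michael addition under silyl triflate catalysis, known on 4,4-disubstituted cyclopentenones, in which silyl transfer delivers the regiodefined C1=C2 enol ether, the new C3 stereocentre being formed without control and erased in step 5.

Step 5
Reactants: 10 methyl 2-[(5S)-3-(tert-butyldimethylsilyloxy)-5-methyl-5-(4-methylpent-4-en-1-yl)cyclopent-2-en-1-yl]acetate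
Product: 11 methyl 2-[(5S)-5-methyl-5-(4-methylpent-4-en-1-yl)-3-oxocyclopent-1-en-1-yl]acetate
Conditions: Pd(OAc)2 (1.1 equiv), MeCN, rt to 40 °C
Reagents that add atoms: none
Why: Saegusa–Ito oxidation in which divalent palladium attacks the enol ether at C2 and β-hydride elimination of the C3 hydrogen restores the enone with the acetate arm on C3, the position of the silyl enol ether fixing the regiochemistry.

Step 6
Reactants: 11 methyl 2-[(5S)-5-methyl-5-(4-methylpent-4-en-1-yl)-3-oxocyclopent-1-en-1-yl]acetate
Product: 12 methyl 2-[(3aR,7aS)-4,4,7a-trimethyl-2-oxooctahydro-3aH-inden-3a-yl]acetate (cis-fused)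
Conditions: Fe(acac)3 (30 mol %), PhSiH3 (2.5 equiv), EtOH (0.02 M), 60 °C
Reagents that add atoms: none
Why: Fe(acac)3 and PhSiH3 in EtOH form an iron hydride that passes a hydrogen atom to the terminal CH2 of the isopropenyl group, which finishes the C11 gem-dimethyl unit and leaves a nucleophilic tertiary radical at C11; this radical adds to the enone β-carbon C3, and the C2 α-keto radical so formed is reduced to an iron enolate and protonated by the solvent. The closest known reaction type is the iron-catalysed reductive olefin coupling (a hydrogen-atom-transfer Giese addition), whose intramolecular form is established for joining two fully substituted carbons. Ring A closes in the 6-exo-trig mode, since C11 bonds to C3 while C2 stays outside the new six-membered ring. The one new stereocentre, C3, is controlled by C7: the C8–C10 tether leaves C7 on one face of ring C and can bring C11 to C3 only on that face, so the hydrindanone is cis-fused with the C4 arm and the C7 methyl on the same side (3aR,7aS). The step needs hydrogen-atom transfer to one of two alkenes and attack at C3 rather than C2; the electron-rich, unhindered 1,1-disubstituted alkene takes up the hydrogen atom far faster than the electron-poor trisubstituted enone, and polarity matching together with the 6-exo over 7-endo preference sends the radical to C3. A shift of the enone into the exocyclic C3=C4 enoate would do no harm, because C3 is the β-carbon of that acceptor too and the same product results.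

Step 7
Reactants: 12 methyl 2-[(3aR,7aS)-4,4,7a-trimethyl-2-oxooctahydro-3aH-inden-3a-yl]acetate
Product: 13 (3aS,7aS)-3a-(2-hydroxyethyl)-4,4,7a-trimethyloctahydro-1H-inden-2-ol (both C1 carbinol epimers)
Conditions: LiAlH4 (2 equiv), THF, 0 °C to rt; then H2O
Reagents that add atoms: none
Why: Standard LiAlH4 reduction of ester and ketone together, which avoids a protecting group on C1, the C1 carbinol centre forming as a mixture that is removed again in step 8.

Step 8
Reactants: 13 (3aS,7aS)-3a-(2-hydroxyethyl)-4,4,7a-trimethyloctahydro-1H-inden-2-ol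
Product: 15 2-[(3aS,7aS)-4,4,7a-trimethyl-2-oxooctahydro-3aH-inden-3a-yl]acetaldehyde, via bis(alkoxysulfonium) salt 14 (not isolated)
Conditions: (COCl)2 (3 equiv), DMSO (6 equiv), CH2Cl2, −78 °C; Et3N (10 equiv), −78 to 0 °C
Reagents that add atoms: none
Why: Swern oxidation, chosen because both alcohols are activated at −78 °C before base is added, so that no hydroxy aldehyde is present that could close to a lactol and be over-oxidised to a lactone.

Step 9
Reactants: 15 2-[(3aS,7aS)-4,4,7a-trimethyl-2-oxooctahydro-3aH-inden-3a-yl]acetaldehyde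
Product: 16 tricyclic ketol (C1 ketone and C5 hydroxyl; C5 epimers; C3 C6 C7 as in 28)
Conditions: K2CO3 (0.3 equiv), MeOH, rt
Reagents that add atoms: none
Why: Intramolecular aldol addition (5-enolexo-exo-trig) under reversible base catalysis, in which both enolates of the C1 ketone form but C2 could only close a cyclobutanol whereas C6 reaches C5 through a five-membered transition state; dehydration is barred by Bredt's rule, C6 is fixed because the C4–C5 arm hangs on one face of ring C, and C5 forms as an epimer mixture (endo expected to prevail) that is levelled in steps 14 and 15.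

Step 10
Reactants: 16 tricyclic ketol
Product: 17 tricyclic ketol triethylsilyl ether (C1 ketone and C5 OSiEt3)
Conditions: Et3SiOTf (1.3 equiv), 2,6-lutidine (2 equiv), CH2Cl2, −78 to 0 °C
Reagents that add atoms: triethylsilyl trifluoromethanesulfonate, CC[Si](CC)(CC)OS(=O)(=O)C(F)(F)F
Why: Silylation of a hindered secondary alcohol with a silyl triflate and a non-nucleophilic base, which blocks retro-aldol opening before strong base is used.

Step 11
Reactants: 17 tricyclic ketol triethylsilyl ether
Product: 19 tricyclic enol triflate (C1(OTf)=C2 and C5 OSiEt3), via potassium enolate 18 (not isolated)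
Conditions: KN(SiMe3)2 (1.3 equiv), THF, −78 to −20 °C; PhNTf2 (1.4 equiv), −78 °C to rt
Reagents that add atoms: N-phenylbis(trifluoromethanesulfonimide), O=S(=O)(N(c1ccccc1)S(=O)(=O)C(F)(F)F)C(F)(F)F
Why: Enol triflate formation from a potassium enolate as practised on camphor-type ketones, where C6 is a bridgehead so that only C2 can be deprotonated, and where the route thereby avoids a carbonyl addition at C1, whose exo face is covered by C8H2 and whose endo face is covered by an endo C5 silyloxy group.

Step 12
Reactants: 19 tricyclic enol triflate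
Product: 20 tricyclic allylsilane (C1(CH2SiMe3)=C2 and C5 OSiEt3)
Conditions: Me3SiCH2MgCl (2 equiv), Pd(PPh3)4 (5 mol %), LiCl (3 equiv), THF, rt to 45 °C
Reagents that add atoms: (trimethylsilyl)methylmagnesium chloride, C[Si](C)(C)C[Mg]Cl
Why: Kumada–Corriu cross-coupling of an alkenyl triflate with Me3SiCH2MgCl under zerovalent palladium catalysis, the standard entry to allylsilanes, which brings in the last skeletal carbon without touching a stereocentre.

Step 13
Reactants: 20 tricyclic allylsilane
Product: 21 tricyclic homoallylic alcohol (C1=CH2 and C5 hydroxyl; C5 epimers)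
Conditions: p-TsOH·H2O (20 mol %), MeOH/CH2Cl2 (1:1), 0 °C to rt
Reagents that add atoms: none
Why: Acid-catalysed protodesilylation of the allylsilane (SE2′), in which the proton adds to C2, the β-silyl cation at C1 loses silicon and the double bond ends up exocyclic as C1=CH2, while the same acid in MeOH removes the triethylsilyl ether.

Step 14
Reactants: 21 tricyclic homoallylic alcohol
Product: 22 tricyclic ketone (C1=CH2 and C5 ketone)
Conditions: Dess–Martin periodinane (1.5 equiv), CH2Cl2, 0 °C to rt
Reagents that add atoms: none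
Why: Dess–Martin oxidation converges both C5 epimers on one ketone, and the β,γ-unsaturated ketone cannot slip into conjugation because that would need an enol at bridgehead C6 (Bredt's rule).

Step 15
Reactants: 22 tricyclic ketone
Product: 23 (1R,6S,7R,8R)-2,2,6-trimethyl-11-methylidenetricyclo[5.2.2.0(1,6)]undecan-8-ol (exo C5 alcohol; 3R 5R 6R 7S in the numbering used here)
Conditions: LiAlH4 (1 equiv), Et2O, −78 to 0 °C; then H2O
Reagents that add atoms: none
Why: Hydride reduction of a norbornanone carrying a syn substituent on the one-carbon bridge (the camphor-to-isoborneol pattern), in which the C7 methyl hangs over the exo face of C5 so that hydride arrives from the endo face, further opened by sp2 C1, and sets C5 as the exo alcohol (5R).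

Step 16
Reactants: 24 caffeic acid
Product: 26 (E)-3-[3,4-bis(tert-butyldimethylsilyloxy)phenyl]prop-2-enoic acid, via tris-silyl derivative 25 (not isolated)
Conditions: t-BuMe2SiCl (3.5 equiv), imidazole (7 equiv), DMF, rt; then AcOH/THF/H2O (3:1:1), rt
Reagents that add atoms: tert-butyldimethylsilyl chloride, CC(C)(C)[Si](C)(C)Cl
Why: Exhaustive silylation followed by selective hydrolysis of the labile silyl ester, which leaves the two aryl silyl ethers and the E-alkene in place.

Step 17
Reactants: 23 exo C5 alcohol; 26 (E)-3-[3,4-bis(tert-butyldimethylsilyloxy)phenyl]prop-2-enoic acid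
Product: 27 bis-silylated caffeate of 23
Conditions: DCC (1.5 equiv), DMAP (0.5 equiv), CH2Cl2, rt
Reagents that add atoms: none
Why: Steglich esterification of the hindered exo alcohol through the acylpyridinium ion, with retention at C5 because the C5–O bond is not broken.

Step 18
Reactants: 27 bis-silylated caffeate of 23
Product: 28 target caffeate CNP0308742.2
Conditions: Bu4NF (2.5 equiv), AcOH (2.5 equiv), THF, 0 °C
Reagents that add atoms: none
Why: Fluoride cleavage of aryl silyl ethers buffered with AcOH, mild enough for the cinnamate ester, the free catechol and the acid-sensitive methylenenorbornane.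

## Compound list

1 | 5-bromo-2-methylpent-1-ene | C=C(C)CCCBr | starting material
2 | 3-ethoxycyclopent-2-en-1-one | CCOC1=CC(=O)CC1 | starting material
3 | (4-methylpent-4-en-1-yl)magnesium bromide | C=C(C)CCC[Mg]Br | intermediate
4 | 3-ethoxy-1-(4-methylpent-4-en-1-yl)cyclopent-2-en-1-ol (bromomagnesium alkoxide until the acid quench) | CCOC1=CC(O)(CCCC(C)=C)CC1 | intermediate
5 | 3-(4-methylpent-4-en-1-yl)cyclopent-2-en-1-one | C=C(C)CCCC1=CC(=O)CC1 | intermediate
6 | dimethylaluminium (3R)-3-methyl-3-(4-methylpent-4-en-1-yl)cyclopent-1-en-1-olate | C[Al](C)OC1=C[C@](C)(CCCC(C)=C)CC1 | intermediate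
7 | (3R)-3-methyl-3-(4-methylpent-4-en-1-yl)cyclopentan-1-one | O=C1C[C@](C)(CCCC(C)=C)CC1 | intermediate
8 | (4S)-4-methyl-4-(4-methylpent-4-en-1-yl)cyclopent-2-en-1-one | O=C1C[C@](C)(CCCC(C)=C)C=C1 | intermediate
9 | tert-butyl[(1-methoxyethenyl)oxy]dimethylsilane | C=C(OC)O[Si](C)(C)C(C)(C)C | starting material
10 | methyl 2-[(5S)-3-(tert-butyldimethylsilyloxy)-5-methyl-5-(4-methylpent-4-en-1-yl)cyclopent-2-en-1-yl]acetate, C3 epimers | COC(=O)CC1C=C(O[Si](C)(C)C(C)(C)C)C[C@]1(C)CCCC(C)=C | intermediate
11 | methyl 2-[(5S)-5-methyl-5-(4-methylpent-4-en-1-yl)-3-oxocyclopent-1-en-1-yl]acetate | COC(=O)CC1=CC(=O)C[C@]1(C)CCCC(C)=C | intermediate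
12 | methyl 2-[(3aR,7aS)-4,4,7a-trimethyl-2-oxooctahydro-3aH-inden-3a-yl]acetate | COC(=O)C[C@@]12CC(=O)C[C@]1(C)CCCC2(C)C | intermediate
13 | (3aS,7aS)-3a-(2-hydroxyethyl)-4,4,7a-trimethyloctahydro-1H-inden-2-ol, C1 epimers | OCC[C@@]12CC(O)C[C@]1(C)CCCC2(C)C | intermediate
14 | bis(dimethylalkoxysulfonium) dichloride of 13 | C[S+](C)OCC[C@@]12CC(O[S+](C)C)C[C@]1(C)CCCC2(C)C.[Cl-].[Cl-] | intermediate
15 | 2-[(3aS,7aS)-4,4,7a-trimethyl-2-oxooctahydro-3aH-inden-3a-yl]acetaldehyde | O=CC[C@@]12CC(=O)C[C@]1(C)CCCC2(C)C | intermediate
16 | tricyclic ketol, C1 ketone, C5 OH (C5 epimers) | O=C1C[C@]23CC(O)[C@H]1[C@]2(C)CCCC3(C)C | intermediate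
17 | triethylsilyl ether of 16 | O=C1C[C@]23CC(O[Si](CC)(CC)CC)[C@H]1[C@]2(C)CCCC3(C)C | intermediate
18 | potassium C1=C2 enolate of 17 | [K+].[O-]C1=C[C@]23CC(O[Si](CC)(CC)CC)[C@H]1[C@]2(C)CCCC3(C)C | intermediate
19 | tricyclic enol triflate, C1(OTf)=C2 | O=S(=O)(OC1=C[C@]23CC(O[Si](CC)(CC)CC)[C@H]1[C@]2(C)CCCC3(C)C)C(F)(F)F | intermediate
20 | tricyclic allylsilane, C1(CH2SiMe3)=C2 | C[Si](C)(C)CC1=C[C@]23CC(O[Si](CC)(CC)CC)[C@H]1[C@]2(C)CCCC3(C)C | intermediate
21 | tricyclic alcohol, C1=CH2, C5 OH (C5 epimers) | C=C1C[C@]23CC(O)[C@H]1[C@]2(C)CCCC3(C)C | intermediate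
22 | tricyclic ketone, C1=CH2, C5 ketone | C=C1C[C@]23CC(=O)[C@H]1[C@]2(C)CCCC3(C)C | intermediate
23 | (1R,6S,7R,8R)-2,2,6-trimethyl-11-methylidenetricyclo[5.2.2.0(1,6)]undecan-8-ol (exo C5 alcohol) | C=C1C[C@]23C[C@@H](O)[C@H]1[C@]2(C)CCCC3(C)C | intermediate
24 | caffeic acid | O=C(O)/C=C/c1ccc(O)c(O)c1 | starting material
25 | tert-butyldimethylsilyl (E)-3-[3,4-bis(tert-butyldimethylsilyloxy)phenyl]prop-2-enoate | CC(C)(C)[Si](C)(C)OC(=O)/C=C/c1ccc(O[Si](C)(C)C(C)(C)C)c(O[Si](C)(C)C(C)(C)C)c1 | intermediate
26 | (E)-3-[3,4-bis(tert-butyldimethylsilyloxy)phenyl]prop-2-enoic acid | O=C(O)/C=C/c1ccc(O[Si](C)(C)C(C)(C)C)c(O[Si](C)(C)C(C)(C)C)c1 | intermediate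
27 | bis-silylated caffeate of 23 | C=C1C[C@]23C[C@@H](OC(=O)/C=C/c4ccc(O[Si](C)(C)C(C)(C)C)c(O[Si](C)(C)C(C)(C)C)c4)[C@H]1[C@]2(C)CCCC3(C)C | intermediate
28 | CNP0308742.2, caffeate of 23 (3R,5R,6R,7S) | C=C1C[C@]23C[C@@H](OC(=O)/C=C/c4ccc(O)c(O)c4)[C@H]1[C@]2(C)CCCC3(C)C | target

## Step count and risks

Total steps: 18
Longest linear sequence: 17 steps (steps 1–15, 17 and 18)

Steps most likely to fail:

**1. Step 6.**
- **What may go wrong:** the 6-exo attack on a β,β-disubstituted enone carbon flanked by quaternary C7 may be slow. It could then lose out to capture of the C11 radical by a second hydrogen atom (net hydrogenation of the isopropenyl group), or to reversible hydrogen-atom transfer that moves the alkene into the chain.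
- **Fallback:** it sets out from 11 and makes the same radical without a metal hydride. Markovnikov addition of HBr (33 % in AcOH, CH2Cl2, 0 °C) should give the tertiary bromide methyl 2-[(5S)-5-(4-bromo-4-methylpentyl)-5-methyl-3-oxocyclopent-1-en-1-yl]acetate F1. Syringe-pump addition of Bu3SnH and AIBN in refluxing toluene then generates the C11 radical by bromine abstraction at a low concentration of hydrogen donor (classical tin hydride Giese cyclisation). The route is rejoined at 12.

**2. Step 9.**
- **What may go wrong:** the aldol addition is an equilibrium. The strain of the new bicyclo[2.2.1] unit may leave it on the side of the open keto aldehyde, or the ketol may reopen during handling.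
- **Fallback:** it sets out from 12 and closes ring B irreversibly with an allylsilane.
  - Deprotonation with KN(SiMe3)2 and trapping with PhNTf2 should give the C1=C6 enol triflate methyl 2-[(3aR,7aS)-4,4,7a-trimethyl-2-(trifluoromethylsulfonyloxy)-3,4,5,6,7,7a-hexahydro-3aH-inden-3a-yl]acetate F2. Its C1=C2 regioisomer is separated and could not cyclise in any case.
  - Negishi coupling with Me3SiCH2ZnCl and Pd(PPh3)4 spares the ester and gives the allylsilane methyl 2-[(3aR,7aS)-4,4,7a-trimethyl-2-(trimethylsilylmethyl)-3,4,5,6,7,7a-hexahydro-3aH-inden-3a-yl]acetate F3.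
  - Reduction with i-Bu2AlH in toluene at −78 °C gives the aldehyde 2-[(3aR,7aS)-4,4,7a-trimethyl-2-(trimethylsilylmethyl)-3,4,5,6,7,7a-hexahydro-3aH-inden-3a-yl]acetaldehyde F4.
  - BF3·OEt2 in CH2Cl2 at −78 °C triggers an intramolecular Hosomi–Sakurai reaction. C6 attacks C5 and loss of silicon creates C1=CH2 in the same event.
  - The route is rejoined at 21, and steps 7–13 are bypassed.

**3. Step 2.**
- **What may go wrong:** methyl transfer to a five-membered β-alkyl enone may be slow and may show poor facial selectivity, which would erode the enantiomeric purity of everything downstream.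
- **Fallback:** it sets out from 1 (as Grignard reagent 3) and moves the enantio-determining event from the C7–CH3 bond to the C7–C8 bond. Reagent 3 is added to commercial 3-methylcyclopent-2-en-1-one under Cu(OTf)2 and a chiral hydroxyalkyl imidazolinium salt (N-heterocyclic carbene ligand) in Et2O at −30 °C. This gives bromomagnesium (3R)-3-methyl-3-(4-methylpent-4-en-1-yl)cyclopent-1-en-1-olate F5, which is protonated on work-up with 1 M HCl. The route is rejoined at 7, and step 1 is no longer needed.

## Further compounds

F1 | step 6 | methyl 2-[(5S)-5-(4-bromo-4-methylpentyl)-5-methyl-3-oxocyclopent-1-en-1-yl]acetate | COC(=O)CC1=CC(=O)C[C@]1(C)CCCC(C)(C)Br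
F2 | step 9 | methyl 2-[(3aR,7aS)-4,4,7a-trimethyl-2-(trifluoromethylsulfonyloxy)-3,4,5,6,7,7a-hexahydro-3aH-inden-3a-yl]acetate | COC(=O)C[C@@]12CC(OS(=O)(=O)C(F)(F)F)=C[C@]1(C)CCCC2(C)C
F3 | step 9 | methyl 2-[(3aR,7aS)-4,4,7a-trimethyl-2-(trimethylsilylmethyl)-3,4,5,6,7,7a-hexahydro-3aH-inden-3a-yl]acetate | COC(=O)C[C@@]12CC(C[Si](C)(C)C)=C[C@]1(C)CCCC2(C)C
F4 | step 9 | 2-[(3aR,7aS)-4,4,7a-trimethyl-2-(trimethylsilylmethyl)-3,4,5,6,7,7a-hexahydro-3aH-inden-3a-yl]acetaldehyde | O=CC[C@@]12CC(C[Si](C)(C)C)=C[C@]1(C)CCCC2(C)C
F5 | step 2 | bromomagnesium (3R)-3-methyl-3-(4-methylpent-4-en-1-yl)cyclopent-1-en-1-olate | Br[Mg]OC1=C[C@](C)(CCCC(C)=C)CC1
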